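**What I had.** Over the 8.0 h allowed at constant temperature, I had two earlier runs and a new flask charged with more catalyst.

all flasks: starting material 0.11 M
- west: second substrate 0.22 M; precatalyst 28 µM; run made earlier
- east: second substrate 0.22 M; precatalyst 41 µM; run made earlier
- flask: second substrate 0.220 M; precatalyst 55 µM; time 8.0 h

| run | time / h | target / % |
|---|---|---|
| west | 1.33 | 5.9 |
| west | 2.00 | 8.7 |
| west | 3.00 | 13.4 |
| west | 5.00 | 17.5 |
| west | 8.00 | 19.2 |
| east | 1.33 | 7.2 |
| east | 2.00 | 11.8 |
| east | 3.00 | 17.3 |
| east | 5.00 | 24.2 |
| east | 8.00 | 25.2 |

(standard deviation of a reading: 0.5 percentage points)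

* the best time, 8.0 h at the latest, for target
* the amount of target, in percent of the starting material charged, at that time

**Main step.** I first took the catalysed step by itself, with target growing in proportion to catalyst and time. The first east reading, scaled to [precatalyst] of 55 µM and carried to 8.0 h, gave 58.1% for the flask.

**Competing loss.** But east itself read just 25.2% at 8.00 h, below the 43.3% that the same line gave at its own loading. So I added a loss of starting material that ran without catalyst. Target over the rest of the charge at the last reading, divided by the [precatalyst] charged, came to 8490 L mol⁻¹ in west and 8220 L mol⁻¹ in east, and their mean was 8350 L mol⁻¹. I called this the odds per catalyst, a selectivity factor per unit of catalyst. For the flask it gave odds of 0.459, so a ceiling of 31.5%.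

**Slow loss.** From 5.00 h to 8.0 h, west gained 1.7 percentage points and east 1 point. A straight line through these gave the flask 0.25 points, against a scatter of 0.5 points. I therefore added a slow loss of target and expected the maximum between those times.

**Forecast.** The forecast gave 30.5% at 8 h: “There is no clear sign of product loss”. Its height was close to my ceiling, and its time stood at the late end of my window.

**Result.** The flask reached 28.9% at 5.46 h, and held 26.2% of target at 8.00 h.

    second substrate + loaded enzyme ⇌ second complex (K = 16.0 L mol⁻¹, k = 1480 L mol⁻¹ min⁻¹)
    target + first product → side product (k = 0.0632 L mol⁻¹ min⁻¹)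
    second complex → free enzyme + target (k = 52.2 min⁻¹)
    starting material + free enzyme ⇌ first complex (K = 9.70 L mol⁻¹, k = 7400 L mol⁻¹ min⁻¹)
    starting material + second substrate → uncatalysed product (k = 0.0196 L mol⁻¹ min⁻¹)
    precatalyst → free enzyme (k = 0.0270 min⁻¹)
    first complex → loaded enzyme + first product (k = 10.8 min⁻¹)

**Neighbour.** At its maximum, at 5.46 h, the flask read 7390 L mol⁻¹, below the carried 8350 L mol⁻¹, and held 9.85% of side product at that time. For the neighbour charged with [precatalyst] of 2.2 × 10⁻⁴ M, the same odds per catalyst gave odds of 1.84, so 64.8%. That neighbour reached 50.7%, and at 8.00 h it held 26.1% of target and 46.3% of side product.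

(The data are calculated for substances that don't exist; the scatter is artificial.)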